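## Retrosynthetic overview

1. The target comes from its heptaacetate, which is made by a Heck reaction between the C4–Br of ring A and 4-acetoxystyrene. Methyl ethers and the carbonate are exchanged for acetates before the acid-sensitive stilbene exists.
2. Ring B (O1–C2–C3–C3a–C7a) comes from a two-atom ring expansion of an (R,R)-trans-2,3-diaryloxirane. The two triple-bond carbons of 3-bromo-5-methoxybenzyne (future C7a and C3a) insert into the O–C3 bond, which also delivers the whole of ring A.
3. Enabling feature: O1 and C3 sit on the neighbouring carbons C7a/C3a of ring A, right beside C4. A bromine at C4 steers the aryne and later becomes the styryl group. C3 is para-alkoxybenzylic because O1' of ring D stands para to C5' on ring C, and the C2 aryl group can be switched off as a carbonate.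
4. The oxirane comes from Shi epoxidation of the E-stilbene, which is made by Heck coupling at the C5'–Br of the ring C/D unit.
5. Ring D comes from an enantioselective dirhodium-carbene 1,5-C–H insertion of a diaryldiazomethane built from 5-bromo-ortho-vanillin, followed by C2' epimerisation. Order of ring formation: D, then the oxirane, then B (together with A).

Key step: step 10

Locants: unprimed locants refer to the styryl-bearing dihydrobenzofuran (benzo ring A, heterocycle B). Primed locants refer to the second dihydrobenzofuran (benzo ring C, heterocycle D). The target is (2S,3S,2'R,3'R), with both rings trans.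

Assumption: Rh2(R-PTAD)4, dirhodium tetrakis[(R)-(1-adamantyl)(phthalimido)acetate], is taken to give the (2S,3R)-cis product in step 5. Should the first run show the opposite sense, the equally available Rh2(S-PTAD)4 is used and nothing else changes.

## Route

Step 1
Reactants: 1 5-bromo-2-hydroxy-3-methoxybenzaldehyde; 2 4-methoxybenzyl chloride
Product: 3 5-bromo-3-methoxy-2-[(4-methoxybenzyl)oxy]benzaldehyde
Conditions: K2CO3, DMF, 60 °C
Reagents that add atoms: none
Why: Williamson ether synthesis on the acidic ortho-formyl phenol, in which the benzylic CH2 introduced is the future C2' and already carries its aryl group.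

Step 2
Reactants: 3 5-bromo-3-methoxy-2-[(4-methoxybenzyl)oxy]benzaldehyde; 4 1-bromo-3,5-dimethoxybenzene
Product: 6 racemic {5-bromo-3-methoxy-2-[(4-methoxybenzyl)oxy]phenyl}(3,5-dimethoxyphenyl)methanol, via Grignard reagent 5 (not isolated)
Conditions: 4, Mg, THF, 40 °C; then 3, THF, 0 °C; aq NH4Cl
Reagents that add atoms: none
Why: Grignard addition to the aldehyde should be much faster at 0 °C than bromine–magnesium exchange at the aryl bromide of 3, and the racemic carbinol centre is erased in step 3.

Step 3
Reactants: 6 racemic diarylmethanol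
Product: 7 {5-bromo-3-methoxy-2-[(4-methoxybenzyl)oxy]phenyl}(3,5-dimethoxyphenyl)methanone
Conditions: activated MnO2, CH2Cl2, rt
Reagents that add atoms: none
Why: MnO2 oxidation of a doubly benzylic alcohol leaves aryl ethers, the benzyl ether and the bromide untouched.

Step 4
Reactants: 7 diaryl ketone
Product: 8 hydrazone of 7 (E/Z mixture)
Conditions: N2H4·H2O, AcOH (cat.), EtOH, 80 °C
Reagents that add atoms: hydrazine, NN
Why: Acid-catalysed hydrazone condensation on a benzophenone with a single ortho substituent, and the C=N geometry is irrelevant because it is lost in step 5.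

Step 5
Reactants: 8 hydrazone
Product: 10 (2S,3R)-5-bromo-3-(3,5-dimethoxyphenyl)-7-methoxy-2-(4-methoxyphenyl)-2,3-dihydro-1-benzofuran (cis), via diaryldiazomethane 9 (not isolated)
Conditions: MnO2, CH2Cl2, 0 °C, filter; then Rh2(R-PTAD)4 (1 mol %), CH2Cl2, 0 °C to rt
Reagents that add atoms: none
Why: Hydrazone dehydrogenation followed by enantioselective intramolecular 1,5-C–H insertion of a donor/donor dirhodium carbene into the ether-activated para-methoxybenzylic CH2 closes ring D, the chiral carboxylate ligands choosing the carbene face and the enantiotopic C–H bond (C3' and C2') and the compact hydride-transfer-like transition state giving the cis ring.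

Step 6
Reactants: 10 cis-dihydrobenzofuran
Product: 11 (2R,3R)-5-bromo-3-(3,5-dimethoxyphenyl)-7-methoxy-2-(4-methoxyphenyl)-2,3-dihydro-1-benzofuran (trans)
Conditions: CF3CO2H, CH2Cl2, 0 °C to rt
Reagents that add atoms: none
Why: Acid-catalysed epimerisation by reversible heterolysis of the C2'–O1' bond to a para-methoxybenzylic cation, which recloses to the thermodynamically preferred trans ring, so the untouched C3' dictates the (2'R) configuration.

Step 7
Reactants: 11 trans-bromide; 12 tert-butyl 4-vinylphenyl carbonate
Product: 13 tert-butyl 4-{(E)-2-[(2R,3R)-3-(3,5-dimethoxyphenyl)-7-methoxy-2-(4-methoxyphenyl)-2,3-dihydro-1-benzofuran-5-yl]ethenyl}phenyl carbonate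
Conditions: Pd2(dba)3 (2 mol %), [HP(t-Bu)3]BF4 (8 mol %), Cy2NMe, 1,4-dioxane, 70 °C
Reagents that add atoms: none
Why: Mizoroki–Heck reaction in which the electron-rich bulky phosphine on zerovalent palladium activates the unhindered but electron-rich C5'–Br at a temperature the carbonate tolerates, and syn insertion with syn β-hydride elimination gives the E-alkene.

Step 8
Reactants: 13 E-stilbene
Product: 14 tert-butyl 4-[(2R,3R)-3-{(2R,3R)-3-(3,5-dimethoxyphenyl)-7-methoxy-2-(4-methoxyphenyl)-2,3-dihydro-1-benzofuran-5-yl}oxiran-2-yl]phenyl carbonate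
Conditions: D-fructose-derived Shi ketone (30 mol %), KHSO5 (as 2KHSO5·KHSO4·K2SO4), K2CO3, Bu4NHSO4, Na2B4O7/Na2H2EDTA buffer, MeCN–CH2(OMe)2–H2O, 0 °C; filtration through Et3N-deactivated silica, used at once
Reagents that add atoms: potassium peroxymonosulfate, [K+].[O-]S(=O)(=O)OO
Why: Shi epoxidation, in which the chiral dioxirane attacks E-stilbenes through a spiro transition state and the D-fructose-derived ketone gives the (R,R)-oxirane under catalyst control (both oxirane carbons), while the basic buffer protects the acid-labile product and the hindered carbonate should survive the short time at 0 °C.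

Step 9
Reactants: 15 2,6-dibromo-4-methoxyphenol
Product: 19 2-bromo-4-methoxy-6-(trimethylsilyl)phenyl trifluoromethanesulfonate, via silyl ether 16 (not isolated), via aryllithium 17 (not isolated), via lithium phenolate 18 (not isolated)
Conditions: (Me3Si)2NH, THF, 65 °C, concentrate; n-BuLi (1.05 equiv), THF, −78 °C; Tf2O, −78 to 0 °C
Reagents that add atoms: hexamethyldisilazane, C[Si](C)(C)N[Si](C)(C)C; trifluoromethanesulfonic anhydride, O=S(=O)(OS(=O)(=O)C(F)(F)F)C(F)(F)F
Why: Single bromine–lithium exchange triggers a retro-Brook O-to-C silyl shift and the released phenolate is trapped as the triflate, the standard entry to ortho-silylaryl triflates, the second bromine staying because it is meta to the lithiated carbon.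

Step 10
Reactants: 14 (R,R)-oxirane; 19 ortho-silylaryl triflate
Product: 23 tert-butyl 4-[(2S,3S)-4-bromo-3-{(2R,3R)-3-(3,5-dimethoxyphenyl)-7-methoxy-2-(4-methoxyphenyl)-2,3-dihydro-1-benzofuran-5-yl}-6-methoxy-2,3-dihydro-1-benzofuran-2-yl]phenyl carbonate, via 3-bromo-5-methoxybenzyne 20 (not isolated), via aryloxiranium zwitterion 21 (not isolated), via ring-opened zwitterion 22 (not isolated)
Conditions: CsF (6 equiv), 4 Å molecular sieves, MeCN–toluene 1:1, 25 °C, 19 (2.5 equiv) added slowly
Reagents that add atoms: none
Why: Proposed new method: fluoride removes the silyl group of 19 and triflate leaves to give aryne 20, whose carbon remote from bromine (future C7a) takes up the oxirane oxygen of 14, because the C–Br dipole distorts the triple bond so that this carbon is the more linear, more electrophilic and less crowded one and the carbanion develops beside bromine (future C3a), the opposing pull of the 5-methoxy group being one position further away and weaker. In zwitterion 21 the O–C3 bond ionises selectively, since C3 is para-alkoxybenzylic through O1' whereas the aryl group on C2 is deactivated as its tert-butyl carbonate, and the aryl anion of 22 collapses on the cation, so the three-membered ring grows by two atoms into ring B with one new C–O and one new C–C bond on neighbouring carbons of ring A. The closure is a 5-exo-trig attack of C3a on the quinone-methide-like C3=C5' bond of 22, a concerted backside displacement being a geometrically impossible endocyclic substitution, which is why the cation-stabilising aryl group is essential. C2 keeps its configuration because its C–O bond is never broken, and C3 is set trans to the C2 aryl group both by rapid collapse on the face the oxygen has just left (net retention) and by avoidance of eclipsed aryl groups, so the (R,R)-oxirane should give the (2S,3S) ring. The closest known reaction type is the fluoride-triggered insertion of benzyne into the benzylic C–O bond of styrene oxide to give a dihydrobenzofuran; new here are the 2,3-diaryloxirane class, the choice between two benzylic C–O bonds and the transfer of configuration. The step needs ring closure to outrun proton transfer, fluoride capture and loss of bromide from the ortho-bromoaryl anion, which the intramolecular ion-pair collapse, the sparingly soluble CsF and the slow addition of 19 should secure.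

Step 11
Reactants: 23 bromo bis(dihydrobenzofuran)
Product: 24 (2S,3S)-4-bromo-3-[(2R,3R)-3-(3,5-dihydroxyphenyl)-7-hydroxy-2-(4-hydroxyphenyl)-2,3-dihydro-1-benzofuran-5-yl]-2-(4-hydroxyphenyl)-2,3-dihydro-1-benzofuran-6-ol (hexaphenol)
Conditions: BBr3 (12 equiv), CH2Cl2, −78 to 0 °C; ice-water
Reagents that add atoms: none
Why: BBr3 ether cleavage removes the five methyl ethers and the tert-butyl carbonate while no stilbene is yet present to cyclise, and any reversible opening at C2 or C2' recloses to the more stable trans rings under control of the untouched C3 and C3'.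

Step 12
Reactants: 24 hexaphenol
Product: 25 hexaacetate of 24
Conditions: Ac2O, pyridine, DMAP (cat.), CH2Cl2, 0 °C to rt
Reagents that add atoms: acetic anhydride, CC(=O)OC(C)=O
Why: Exhaustive phenol acetylation gives a stable intermediate that can be purified by chromatography, lowers the electron density of ring A for oxidative addition, and installs groups that come off under mild base at the end.

Step 13
Reactants: 25 hexaacetate; 26 4-vinylphenyl acetate
Product: 27 heptaacetate of the target
Conditions: Pd2(dba)3 (5 mol %), [HP(t-Bu)3]BF4 (20 mol %), Cy2NMe, 1,4-dioxane, 90 °C, dark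
Reagents that add atoms: none
Why: Mizoroki–Heck reaction of the ortho-substituted C4–Br with an excess of the styrene, using a monoligated zerovalent palladium catalyst suited to hindered bromides and an amine base that disfavours C–H arylation pathways and spares the acetates, gives the E-stilbene.

Step 14
Reactants: 27 heptaacetate
Product: 28 target CNP0172909.1
Conditions: K2CO3 (cat.), degassed MeOH–THF, 0 °C to rt, argon, dark; then acidic ion-exchange resin
Reagents that add atoms: none
Why: Base-catalysed transesterification of aryl acetates proceeds under conditions that touch neither the E-alkene nor the four stereocentres, which are not acidic enough to epimerise.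

## Compound list

1 | 5-bromo-2-hydroxy-3-methoxybenzaldehyde | O=Cc1cc(Br)cc(OC)c1O | starting material
2 | 4-methoxybenzyl chloride | COc1ccc(CCl)cc1 | starting material
3 | 5-bromo-3-methoxy-2-[(4-methoxybenzyl)oxy]benzaldehyde | O=Cc1cc(Br)cc(OC)c1OCc1ccc(OC)cc1 | intermediate
4 | 1-bromo-3,5-dimethoxybenzene | COc1cc(Br)cc(OC)c1 | starting material
5 | 3,5-dimethoxyphenylmagnesium bromide | COc1cc([Mg]Br)cc(OC)c1 | intermediate
6 | racemic diarylmethanol | OC(c1cc(OC)cc(OC)c1)c1cc(Br)cc(OC)c1OCc1ccc(OC)cc1 | intermediate
7 | diaryl ketone | O=C(c1cc(OC)cc(OC)c1)c1cc(Br)cc(OC)c1OCc1ccc(OC)cc1 | intermediate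
8 | hydrazone of 7 | NN=C(c1cc(OC)cc(OC)c1)c1cc(Br)cc(OC)c1OCc1ccc(OC)cc1 | intermediate
9 | diaryldiazomethane | [N-]=[N+]=C(c1cc(OC)cc(OC)c1)c1cc(Br)cc(OC)c1OCc1ccc(OC)cc1 | intermediate
10 | (2S,3R)-cis-5-bromo-dihydrobenzofuran | Brc1cc(OC)c2c(c1)[C@@H](c1cc(OC)cc(OC)c1)[C@@H](c1ccc(OC)cc1)O2 | intermediate
11 | (2R,3R)-trans-5-bromo-dihydrobenzofuran | Brc1cc(OC)c2c(c1)[C@@H](c1cc(OC)cc(OC)c1)[C@H](c1ccc(OC)cc1)O2 | intermediate
12 | tert-butyl 4-vinylphenyl carbonate | C=Cc1ccc(OC(=O)OC(C)(C)C)cc1 | starting material
13 | E-stilbene carbonate | CC(C)(C)OC(=O)Oc1ccc(/C=C/c2cc(OC)c3c(c2)[C@@H](c2cc(OC)cc(OC)c2)[C@H](c2ccc(OC)cc2)O3)cc1 | intermediate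
14 | (R,R)-trans-diaryloxirane | CC(C)(C)OC(=O)Oc1ccc(cc1)[C@H]1O[C@@H]1c1cc(OC)c2c(c1)[C@@H](c1cc(OC)cc(OC)c1)[C@H](c1ccc(OC)cc1)O2 | intermediate
15 | 2,6-dibromo-4-methoxyphenol | COc1cc(Br)c(O)c(Br)c1 | starting material
16 | (2,6-dibromo-4-methoxyphenoxy)trimethylsilane | COc1cc(Br)c(O[Si](C)(C)C)c(Br)c1 | intermediate
17 | 3-bromo-5-methoxy-2-(trimethylsilyloxy)phenyllithium | COc1cc(Br)c(O[Si](C)(C)C)c([Li])c1 | intermediate
18 | lithium 2-bromo-4-methoxy-6-(trimethylsilyl)phenolate | COc1cc(Br)c([O-])c([Si](C)(C)C)c1.[Li+] | intermediate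
19 | 2-bromo-4-methoxy-6-(trimethylsilyl)phenyl trifluoromethanesulfonate | COc1cc(Br)c(OS(=O)(=O)C(F)(F)F)c([Si](C)(C)C)c1 | intermediate
20 | 3-bromo-5-methoxybenzyne | COC1=CC#CC(Br)=C1 | intermediate
21 | aryloxiranium zwitterion | COc1cc(Br)[c-]c([O+]2[C@H](c3ccc(OC(=O)OC(C)(C)C)cc3)[C@H]2c2cc(OC)c3c(c2)[C@@H](c2cc(OC)cc(OC)c2)[C@H](c2ccc(OC)cc2)O3)c1 | intermediate
22 | ring-opened zwitterion | COc1cc(Br)[c-]c(O[C@H](c2ccc(OC(=O)OC(C)(C)C)cc2)[CH+]c2cc(OC)c3c(c2)[C@@H](c2cc(OC)cc(OC)c2)[C@H](c2ccc(OC)cc2)O3)c1 | intermediate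
23 | (2S,3S,2'R,3'R)-4-bromo bis(dihydrobenzofuran) carbonate | Brc1cc(OC)cc2c1[C@H](c1cc(OC)c3c(c1)[C@@H](c1cc(OC)cc(OC)c1)[C@H](c1ccc(OC)cc1)O3)[C@@H](c1ccc(OC(=O)OC(C)(C)C)cc1)O2 | intermediate
24 | hexaphenol bromide | Brc1cc(O)cc2c1[C@H](c1cc(O)c3c(c1)[C@@H](c1cc(O)cc(O)c1)[C@H](c1ccc(O)cc1)O3)[C@@H](c1ccc(O)cc1)O2 | intermediate
25 | hexaacetate bromide | Brc1cc(OC(C)=O)cc2c1[C@H](c1cc(OC(C)=O)c3c(c1)[C@@H](c1cc(OC(C)=O)cc(OC(C)=O)c1)[C@H](c1ccc(OC(C)=O)cc1)O3)[C@@H](c1ccc(OC(C)=O)cc1)O2 | intermediate
26 | 4-vinylphenyl acetate | C=Cc1ccc(OC(C)=O)cc1 | starting material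
27 | heptaacetate of the target | CC(=O)Oc1ccc(/C=C/c2cc(OC(C)=O)cc3c2[C@H](c2cc(OC(C)=O)c4c(c2)[C@@H](c2cc(OC(C)=O)cc(OC(C)=O)c2)[C@H](c2ccc(OC(C)=O)cc2)O4)[C@@H](c2ccc(OC(C)=O)cc2)O3)cc1 | intermediate
28 | CNP0172909.1 | Oc1ccc(/C=C/c2cc(O)cc3c2[C@H](c2cc(O)c4c(c2)[C@@H](c2cc(O)cc(O)c2)[C@H](c2ccc(O)cc2)O4)[C@@H](c2ccc(O)cc2)O3)cc1 | target

## Step count and risks

Total step count: 14. Longest linear sequence: 13 (steps 1–8 and 10–14); step 9 is a one-step side branch.

**Step 10**
- What may go wrong:
  - The flanked oxirane oxygen may be too poor a nucleophile for the aryne.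
  - The zwitterion may be diverted by internal proton transfer.
  - The ortho-bromoaryl anion may lose bromide.
  - Bond rotation before collapse may erode the trans selectivity.
- Fallback: ring B is built with the carbene C–H insertion already used for ring D, which is known chemistry. It sets out from 11 and comes back at 24.
- Purchased 2-bromo-6-hydroxy-4-methoxybenzaldehyde is alkylated with 2 (K2CO3, DMF) to 2-bromo-4-methoxy-6-[(4-methoxybenzyl)oxy]benzaldehyde F1.
- Compound 11 is converted with n-BuLi (THF, −78 °C) into the C5'-aryllithium F2, which adds to F1 to give the diarylmethanol F3.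
- MnO2 gives the diaryl ketone F4. Hydrazine hydrate under forcing conditions (n-BuOH, 120 °C) gives the hydrazone F5, and MnO2 gives the diaryldiazomethane F6.
- Rh2(S-PTAD)4, the antipode of the catalyst of step 5, gives the cis-(2R,3S) hexamethyl ether F7.
- CF3CO2H as in step 6 epimerises C2 to the trans-(2S,3S) hexamethyl ether F8, and BBr3 as in step 11 gives 24.

**Step 8**
- What may go wrong:
  - The aryl carbonate may hydrolyse in the aqueous carbonate buffer.
  - The para-alkoxybenzylic oxirane may open solvolytically or rearrange during reaction or isolation.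
  - The large lipophilic alkene may dissolve poorly and convert slowly.
- Fallback: catalyst control is given up in favour of a neutral, anhydrous oxidation and separation of diastereomers. It sets out from 13 and comes back at 14.
- Dimethyldioxirane in acetone–CH2Cl2 at −20 °C, worked up by evaporation only, should give 14 together with the (S,S)-oxirane diastereomer F9.
- Because rings C and D are already homochiral, the two are diastereomers. They are separated by preparative HPLC on a polysaccharide phase with a neutral eluent.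

**Step 13**
- What may go wrong:
  - Oxidative addition and alkene insertion may be sluggish at the bromide flanked by the C3 substituent.
  - Hydrodebromination or intramolecular C–H arylation of ring C may compete.
- Fallback: the alkene is brought in preformed as a nucleophile, so that transmetalation replaces carbopalladation. It sets out from 26 and 25 and comes back at 27.
- Cross metathesis of 26 with vinylboronic acid pinacol ester (second-generation Grubbs catalyst, CH2Cl2, 40 °C) gives the (E)-styrylboronate F10.
- Suzuki–Miyaura coupling of F10 with 25 (Pd(OAc)2, SPhos, anhydrous K3PO4, 1,4-dioxane, 80 °C) gives 27.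

## Further compounds

F1 | step 10 | 2-bromo-4-methoxy-6-[(4-methoxybenzyl)oxy]benzaldehyde | O=Cc1c(Br)cc(OC)cc1OCc1ccc(OC)cc1
F2 | step 10 | C5'-aryllithium from 11 | [Li]c1cc(OC)c2c(c1)[C@@H](c1cc(OC)cc(OC)c1)[C@H](c1ccc(OC)cc1)O2
F3 | step 10 | diarylmethanol (carbinol epimers) | OC(c1c(Br)cc(OC)cc1OCc1ccc(OC)cc1)c1cc(OC)c2c(c1)[C@@H](c1cc(OC)cc(OC)c1)[C@H](c1ccc(OC)cc1)O2
F4 | step 10 | diaryl ketone | O=C(c1c(Br)cc(OC)cc1OCc1ccc(OC)cc1)c1cc(OC)c2c(c1)[C@@H](c1cc(OC)cc(OC)c1)[C@H](c1ccc(OC)cc1)O2
F5 | step 10 | hydrazone of F4 | NN=C(c1c(Br)cc(OC)cc1OCc1ccc(OC)cc1)c1cc(OC)c2c(c1)[C@@H](c1cc(OC)cc(OC)c1)[C@H](c1ccc(OC)cc1)O2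
F6 | step 10 | diaryldiazomethane | [N-]=[N+]=C(c1c(Br)cc(OC)cc1OCc1ccc(OC)cc1)c1cc(OC)c2c(c1)[C@@H](c1cc(OC)cc(OC)c1)[C@H](c1ccc(OC)cc1)O2
F7 | step 10 | cis-(2R,3S) hexamethyl ether | Brc1cc(OC)cc2c1[C@H](c1cc(OC)c3c(c1)[C@@H](c1cc(OC)cc(OC)c1)[C@H](c1ccc(OC)cc1)O3)[C@H](c1ccc(OC)cc1)O2
F8 | step 10 | trans-(2S,3S) hexamethyl ether | Brc1cc(OC)cc2c1[C@H](c1cc(OC)c3c(c1)[C@@H](c1cc(OC)cc(OC)c1)[C@H](c1ccc(OC)cc1)O3)[C@@H](c1ccc(OC)cc1)O2
F9 | step 8 | (S,S)-oxirane diastereomer of 14 | CC(C)(C)OC(=O)Oc1ccc(cc1)[C@@H]1O[C@H]1c1cc(OC)c2c(c1)[C@@H](c1cc(OC)cc(OC)c1)[C@H](c1ccc(OC)cc1)O2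
F10 | step 13 | 4-[(E)-2-(4,4,5,5-tetramethyl-1,3,2-dioxaborolan-2-yl)ethenyl]phenyl acetate | CC(=O)Oc1ccc(/C=C/B2OC(C)(C)C(C)(C)O2)cc1
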